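The benzo ring of the chroman-2,4-dione is held by only two adjacent bonds, C8a–O1 and C4a–C4, which lead through the C2 and C4 carbonyls to the quaternary carbon C3. C3 is therefore built first, as an enantiopure malonic half ester carrying farnesyl, a 3-PMB-oxypropyl arm, a free acid and a hexafluoroisopropyl ester, and the arene is added last as benzyne. In one operation the carboxylate C–O bond takes up benzyne (C8a–O1, C4a–C4) and the resulting phenoxide lactonises on the activated ester (O1–C2), closing the pyran-2,4-dione ring with C3 untouched. The diynone arm is then grown by acylating a separately made (S,Z)-diynyl carbinol.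

Key step: step 8

Assumption: the facial sense of the two catalyst-controlled steps (4 and 14) is taken from the closest analogues; both catalysts exist as either antipode, and the antipode would be used if the first assay showed the opposite sense.

Step 1
Reactants: 1 3-[(4-methoxybenzyl)oxy]propan-1-ol
Product: 2 1-[(3-iodopropoxy)methyl]-4-methoxybenzene
Conditions: I2, PPh3, imidazole, CH2Cl2, 0 °C to rt
Reagents that add atoms: iodine, [I][I]
Why: Appel iodination converts the primary alcohol into the iodide by SN2 displacement of the alkoxyphosphonium ion, and the PMB ether is untouched under these neutral conditions.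

Step 2
Reactants: 3 mono-tert-butyl malonate
Product: 4 tert-butyl 2,2-diphenylethyl malonate
Conditions: 2,2-diphenylethanol, EDC·HCl, DMAP (cat.), CH2Cl2, 0 °C to rt
Reagents that add atoms: 2,2-diphenylethanol, OCC(c1ccccc1)c1ccccc1
Why: Steglich-type carbodiimide esterification of the half acid gives the mixed malonate whose two ester groups (bulky tert-butyl, aryl-rich 2,2-diphenylethyl) are the pair that the chiral phase-transfer catalyst tells apart in step 4.

Step 3
Reactants: 4 tert-butyl 2,2-diphenylethyl malonate; 2 1-[(3-iodopropoxy)methyl]-4-methoxybenzene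
Product: 5 racemic tert-butyl 2,2-diphenylethyl 2-{3-[(4-methoxybenzyl)oxy]propyl}malonate
Conditions: Cs2CO3, DMF, rt (4 in slight excess)
Reagents that add atoms: none
Why: Malonate alkylation (SN2) by the primary iodide under mild carbonate conditions installs the oxygenated three-carbon arm, and the slight excess of malonate holds back dialkylation.

Step 4
Reactants: 5 racemic tert-butyl 2,2-diphenylethyl 2-{3-[(4-methoxybenzyl)oxy]propyl}malonate; 6 (2E,6E)-farnesyl bromide
Product: 7 1-tert-butyl 3-(2,2-diphenylethyl) (2R)-2-{3-[(4-methoxybenzyl)oxy]propyl}-2-[(2E,6E)-3,7,11-trimethyldodeca-2,6,10-trien-1-yl]malonate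
Conditions: (R,R)-3,4,5-trifluorophenyl-NAS bromide, that is (11bR,11'bR)-2,6-bis(3,4,5-trifluorophenyl)-4,4'-spirobi[4,5-dihydro-3H-dinaphtho[2,1-c:1',2'-e]azepinium] bromide (5 mol%), 50% aq KOH, toluene, −40 °C
Reagents that add atoms: none
Why: Enantioselective phase-transfer alkylation, in which the chiral spiro-ammonium cation pairs with the enolate and shields one of its faces, so that the allylic bromide is attacked at C1 (SN2, E,E geometry kept) from the open face and the quaternary carbon is set as R, the arrangement that becomes 3S in the target.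

Step 5
Reactants: 7 1-tert-butyl 3-(2,2-diphenylethyl) (2R)-2-{3-[(4-methoxybenzyl)oxy]propyl}-2-[(2E,6E)-3,7,11-trimethyldodeca-2,6,10-trien-1-yl]malonate
Product: 8 (2R)-2-(tert-butoxycarbonyl)-5-[(4-methoxybenzyl)oxy]-2-[(2E,6E)-3,7,11-trimethyldodeca-2,6,10-trien-1-yl]pentanoic acid
Conditions: KOH, MeOH/THF/H2O, 45 °C; then 1 M HCl, 0 °C, to pH 3
Reagents that add atoms: potassium hydroxide, [K+].[OH-]
Why: Saponification by acyl–oxygen cleavage removes the primary 2,2-diphenylethyl ester while the tert-butyl ester resists hydroxide, the PMB ether and the alkenes are base-stable, and a carbon without hydrogen cannot epimerise.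

Step 6
Reactants: 8 (2R)-2-(tert-butoxycarbonyl)-5-[(4-methoxybenzyl)oxy]-2-[(2E,6E)-3,7,11-trimethyldodeca-2,6,10-trien-1-yl]pentanoic acid
Product: 10 1-tert-butyl 3-(1,1,1,3,3,3-hexafluoropropan-2-yl) (2R)-2-{3-[(4-methoxybenzyl)oxy]propyl}-2-[(2E,6E)-3,7,11-trimethyldodeca-2,6,10-trien-1-yl]malonate, via acid chloride 9 (not isolated)
Conditions: 1-chloro-N,N,2-trimethylprop-1-en-1-amine, CH2Cl2, 0 °C to rt; then (CF3)2CHOH, pyridine, DMAP (cat.), 0 °C to rt
Reagents that add atoms: 1,1,1,3,3,3-hexafluoropropan-2-ol, OC(C(F)(F)F)C(F)(F)F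
Why: Neutral acid chloride formation with the α-chloroenamine and acylation of hexafluoroisopropanol install an activated ester whose alkoxide is a weak base and a poor nucleophile, so that the later ring closure by a phenoxide is downhill and irreversible, which it would not be with a simple alkyl ester.

Step 7
Reactants: 10 1-tert-butyl 3-(1,1,1,3,3,3-hexafluoropropan-2-yl) (2R)-2-{3-[(4-methoxybenzyl)oxy]propyl}-2-[(2E,6E)-3,7,11-trimethyldodeca-2,6,10-trien-1-yl]malonate
Product: 12 (2S)-2-{[(1,1,1,3,3,3-hexafluoropropan-2-yl)oxy]carbonyl}-5-[(4-methoxybenzyl)oxy]-2-[(2E,6E)-3,7,11-trimethyldodeca-2,6,10-trien-1-yl]pentanoic acid, via trimethylsilyl ester 11 (not isolated)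
Conditions: TMSOTf, 2,6-lutidine, CH2Cl2, 0 °C to rt; then pH 5 aqueous buffer
Reagents that add atoms: none
Why: Silyl triflate-mediated tert-butyl ester cleavage (O-silylation, loss of isobutene, hydrolysis of the silyl ester on work-up) frees the acid without protic acid, so the farnesyl alkenes, the PMB ether and the activated ester should survive.

Step 8
Reactants: 12 (2S)-2-{[(1,1,1,3,3,3-hexafluoropropan-2-yl)oxy]carbonyl}-5-[(4-methoxybenzyl)oxy]-2-[(2E,6E)-3,7,11-trimethyldodeca-2,6,10-trien-1-yl]pentanoic acid; 13 2-(trimethylsilyl)phenyl trifluoromethanesulfonate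
Product: 16 (3S)-3-{3-[(4-methoxybenzyl)oxy]propyl}-3-[(2E,6E)-3,7,11-trimethyldodeca-2,6,10-trien-1-yl]chroman-2,4-dione, via potassium carboxylate 14 (not isolated), via potassium 2-acylphenoxide 15 (not isolated)
Conditions: KH (1.0 equiv), THF, 0 °C; then 13 (1.4 equiv), KF, 18-crown-6, THF, 0 °C to rt; aq NH4Cl
Reagents that add atoms: none
Why: Proposed new method: the potassium carboxylate 14 adds through oxygen to benzyne (C8a–O1), the ortho aryl anion attacks the carbonyl of the aryl ester just formed through a four-membered transition state, and the benzoxetene alkoxide opens to the 2-acylphenoxide 15 (C4a–C4), which then acylates itself on the hexafluoroisopropyl ester (O1–C2). The closest known reaction is the insertion of arynes into the C–O bond of carboxylic acids to give 2-hydroxyaryl ketones, extended here by capture of the phenoxide by a neighbouring activated ester. The pyran-2,4-dione ring closes by 6-exo-trig addition–elimination, helped by the fully substituted C3 and made downhill by the weakly basic hexafluoroisopropoxide leaving group, whereas a simple alkyl ester would leave the equilibrium on the ring-open side. No stereocentre is formed; C3 bears no hydrogen, and its configuration follows from which carbonyl is the free acid (it becomes ketone C4) and which is the ester (it becomes lactone C2). The selectivity needed is that the aryl anion attacks the proximal aryl-ester carbonyl and not the distal ester through a six-membered path, which would give the enantiomer; the aryl ester is born in its Z conformation, which holds the distal carbonyl away from the carbanion while the proximal one lies within bonding distance. The preformed salt in THF offers no proton to the aryl anion, and the ionic carboxylate should outrun the ene reaction of benzyne with the farnesyl alkenes.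

Step 9
Reactants: 16 (3S)-3-{3-[(4-methoxybenzyl)oxy]propyl}-3-[(2E,6E)-3,7,11-trimethyldodeca-2,6,10-trien-1-yl]chroman-2,4-dione
Product: 18 3-{(3S)-2,4-dioxo-3-[(2E,6E)-3,7,11-trimethyldodeca-2,6,10-trien-1-yl]chroman-3-yl}propanal, via primary alcohol 17 (not isolated)
Conditions: DDQ, CH2Cl2/pH 7 buffer, 0 °C; organic phase dried; then Dess–Martin periodinane, NaHCO3, CH2Cl2, 0 °C
Reagents that add atoms: none
Why: Oxidative PMB cleavage with DDQ followed at once by Dess–Martin oxidation gives the aldehyde; the alcohol is not isolated because a free hydroxyl five atoms from the acylating lactone carbonyl C2 could translactonise, and both reagents should leave isolated trisubstituted alkenes alone at 0 °C.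

Step 10
Reactants: 18 3-{(3S)-2,4-dioxo-3-[(2E,6E)-3,7,11-trimethyldodeca-2,6,10-trien-1-yl]chroman-3-yl}propanal
Product: 19 3-{(3S)-2,4-dioxo-3-[(2E,6E)-3,7,11-trimethyldodeca-2,6,10-trien-1-yl]chroman-3-yl}propanoic acid
Conditions: NaClO2, NaH2PO4, 2-methylbut-2-ene, t-BuOH/H2O, 0 °C to rt
Reagents that add atoms: sodium chlorite, [Na+].[O-]Cl=O
Why: Pinnick oxidation takes the aldehyde to the acid near pH 4 without base, with 2-methylbut-2-ene scavenging hypochlorous acid so that the farnesyl alkenes and the aryl lactone are spared.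

Step 11
Reactants: 20 dec-2-yn-1-ol
Product: 21 (2Z)-dec-2-en-1-ol
Conditions: H2 (1 atm), Pd/CaCO3 poisoned with Pb(OAc)2 (Lindlar catalyst), quinoline, EtOAc, rt
Reagents that add atoms: none
Why: Lindlar semi-hydrogenation adds hydrogen syn to the alkyne on the poisoned palladium surface and stops at the Z-alkene.

Step 12
Reactants: 21 (2Z)-dec-2-en-1-ol
Product: 22 (2Z)-dec-2-enal
Conditions: Dess–Martin periodinane, NaHCO3, CH2Cl2, 0 °C; used at once
Reagents that add atoms: none
Why: Buffered Dess–Martin oxidation of the allylic alcohol gives the Z-enal under non-isomerising conditions, and immediate use avoids the ready Z to E isomerisation of such enals.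

Step 13
Reactants: 23 1,4-bis(trimethylsilyl)buta-1,3-diyne
Product: 25 buta-1,3-diyn-1-yl(trimethyl)silane, via lithium diynide 24 (not isolated)
Conditions: MeLi·LiBr, Et2O, 0 °C to rt; then H2O, 0 °C; kept as a solution
Reagents that add atoms: none
Why: Mono-desilylation by methyllithium (attack at silicon, loss of tetramethylsilane) stops after one silyl group because the lithium acetylide formed is deactivated, and protonation gives the terminal diyne.

Step 14
Reactants: 22 (2Z)-dec-2-enal; 25 buta-1,3-diyn-1-yl(trimethyl)silane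
Product: 26 (5S,6Z)-1-(trimethylsilyl)tetradec-6-ene-1,3-diyn-5-ol
Conditions: Me2Zn, (R,R)-ProPhenol, that is 2,6-bis{[(2R)-2-(hydroxydiphenylmethyl)pyrrolidin-1-yl]methyl}-4-methylphenol (20 mol%), Ph3P=O (40 mol%), toluene, 0 to 4 °C; aq NH4Cl
Reagents that add atoms: none
Why: Zinc–ProPhenol catalysed asymmetric alkynylation of an enal, in which the diynylzinc formed with Me2Zn is delivered inside the chiral dinuclear zinc pocket to the Re face of the aldehyde, which sets the carbinol carbon as S while the mild conditions should keep the Z-alkene.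

Step 15
Reactants: 26 (5S,6Z)-1-(trimethylsilyl)tetradec-6-ene-1,3-diyn-5-ol
Product: 27 tert-butyl(dimethyl){[(5S,6Z)-1-(trimethylsilyl)tetradec-6-ene-1,3-diyn-5-yl]oxy}silane
Conditions: TBSCl, imidazole, DMF, 0 °C to rt
Reagents that add atoms: tert-butyldimethylsilyl chloride, CC(C)(C)[Si](C)(C)Cl
Why: Standard silylation of the secondary alcohol (imidazole-assisted substitution at silicon) protects the carbinol against acylation in step 17 without touching the stereocentre.

Step 16
Reactants: 27 tert-butyl(dimethyl){[(5S,6Z)-1-(trimethylsilyl)tetradec-6-ene-1,3-diyn-5-yl]oxy}silane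
Product: 28 tert-butyl(dimethyl)[(5S,6Z)-tetradec-6-ene-1,3-diyn-5-yloxy]silane
Conditions: K2CO3 (cat.), MeOH/THF, 0 °C; kept as a solution
Reagents that add atoms: none
Why: Carbonate-catalysed methanolysis cleaves only the alkynyl C–Si bond, since the hindered O-silyl ether exchanges far more slowly.

Step 17
Reactants: 19 3-{(3S)-2,4-dioxo-3-[(2E,6E)-3,7,11-trimethyldodeca-2,6,10-trien-1-yl]chroman-3-yl}propanoic acid; 28 tert-butyl(dimethyl)[(5S,6Z)-tetradec-6-ene-1,3-diyn-5-yloxy]silane
Product: 30 (3S)-3-{(8S,9Z)-8-[(tert-butyldimethylsilyl)oxy]-3-oxoheptadeca-9-ene-4,6-diyn-1-yl}-3-[(2E,6E)-3,7,11-trimethyldodeca-2,6,10-trien-1-yl]chroman-2,4-dione, via acid chloride 29 (not isolated)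
Conditions: 1-chloro-N,N,2-trimethylprop-1-en-1-amine, CH2Cl2, 0 °C; then 28, PdCl2(PPh3)2 (3 mol%), CuI (6 mol%), Et3N, THF, 0 °C to rt
Reagents that add atoms: none
Why: Sonogashira-type acylation, in which the acid chloride adds oxidatively to zerovalent palladium, the copper acetylide of the terminal diyne transmetalates and reductive elimination gives the ynone directly, so that no alkoxide is ever generated five atoms from the acylating lactone, as it would be in an aldehyde addition and oxidation sequence.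

Step 18
Reactants: 30 (3S)-3-{(8S,9Z)-8-[(tert-butyldimethylsilyl)oxy]-3-oxoheptadeca-9-ene-4,6-diyn-1-yl}-3-[(2E,6E)-3,7,11-trimethyldodeca-2,6,10-trien-1-yl]chroman-2,4-dione
Product: 31 (3S)-3-[(8S,9Z)-8-hydroxy-3-oxoheptadeca-9-ene-4,6-diyn-1-yl]-3-[(2E,6E)-3,7,11-trimethyldodeca-2,6,10-trien-1-yl]chroman-2,4-dione
Conditions: HF·pyridine, pyridine, THF, 0 °C
Reagents that add atoms: none
Why: Fluoride-mediated desilylation with buffered HF·pyridine frees the secondary alcohol under mildly acidic conditions that the aryl lactone, the diynone and the allylic-propargylic carbinol should tolerate, giving the target.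

Compound list

1 | 3-[(4-methoxybenzyl)oxy]propan-1-ol | COc1ccc(COCCCO)cc1 | starting material
2 | 1-[(3-iodopropoxy)methyl]-4-methoxybenzene | COc1ccc(COCCCI)cc1 | intermediate
3 | mono-tert-butyl malonate | CC(C)(C)OC(=O)CC(=O)O | starting material
4 | tert-butyl 2,2-diphenylethyl malonate | CC(C)(C)OC(=O)CC(=O)OCC(c1ccccc1)c1ccccc1 | intermediate
5 | racemic tert-butyl 2,2-diphenylethyl 2-{3-[(4-methoxybenzyl)oxy]propyl}malonate | COc1ccc(COCCCC(C(=O)OCC(c2ccccc2)c2ccccc2)C(=O)OC(C)(C)C)cc1 | intermediate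
6 | (2E,6E)-farnesyl bromide | CC(C)=CCC/C(C)=C/CC/C(C)=C/CBr | starting material
7 | 1-tert-butyl 3-(2,2-diphenylethyl) (2R)-2-{3-[(4-methoxybenzyl)oxy]propyl}-2-[(2E,6E)-3,7,11-trimethyldodeca-2,6,10-trien-1-yl]malonate | COc1ccc(COCCC[C@@](C/C=C(\C)CC/C=C(\C)CCC=C(C)C)(C(=O)OCC(c2ccccc2)c2ccccc2)C(=O)OC(C)(C)C)cc1 | intermediate
8 | (2R)-2-(tert-butoxycarbonyl)-5-[(4-methoxybenzyl)oxy]-2-[(2E,6E)-3,7,11-trimethyldodeca-2,6,10-trien-1-yl]pentanoic acid | COc1ccc(COCCC[C@@](C/C=C(\C)CC/C=C(\C)CCC=C(C)C)(C(=O)O)C(=O)OC(C)(C)C)cc1 | intermediate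
9 | tert-butyl (2S)-2-(chlorocarbonyl)-5-[(4-methoxybenzyl)oxy]-2-[(2E,6E)-3,7,11-trimethyldodeca-2,6,10-trien-1-yl]pentanoate | COc1ccc(COCCC[C@@](C/C=C(\C)CC/C=C(\C)CCC=C(C)C)(C(=O)Cl)C(=O)OC(C)(C)C)cc1 | intermediate
10 | 1-tert-butyl 3-(1,1,1,3,3,3-hexafluoropropan-2-yl) (2R)-2-{3-[(4-methoxybenzyl)oxy]propyl}-2-[(2E,6E)-3,7,11-trimethyldodeca-2,6,10-trien-1-yl]malonate | COc1ccc(COCCC[C@@](C/C=C(\C)CC/C=C(\C)CCC=C(C)C)(C(=O)OC(C(F)(F)F)C(F)(F)F)C(=O)OC(C)(C)C)cc1 | intermediate
11 | 1-(1,1,1,3,3,3-hexafluoropropan-2-yl) 3-(trimethylsilyl) (2R)-2-{3-[(4-methoxybenzyl)oxy]propyl}-2-[(2E,6E)-3,7,11-trimethyldodeca-2,6,10-trien-1-yl]malonate | COc1ccc(COCCC[C@@](C/C=C(\C)CC/C=C(\C)CCC=C(C)C)(C(=O)OC(C(F)(F)F)C(F)(F)F)C(=O)O[Si](C)(C)C)cc1 | intermediate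
12 | (2S)-2-{[(1,1,1,3,3,3-hexafluoropropan-2-yl)oxy]carbonyl}-5-[(4-methoxybenzyl)oxy]-2-[(2E,6E)-3,7,11-trimethyldodeca-2,6,10-trien-1-yl]pentanoic acid | COc1ccc(COCCC[C@@](C/C=C(\C)CC/C=C(\C)CCC=C(C)C)(C(=O)OC(C(F)(F)F)C(F)(F)F)C(=O)O)cc1 | intermediate
13 | 2-(trimethylsilyl)phenyl trifluoromethanesulfonate | C[Si](C)(C)c1ccccc1OS(=O)(=O)C(F)(F)F | starting material
14 | potassium (2S)-2-{[(1,1,1,3,3,3-hexafluoropropan-2-yl)oxy]carbonyl}-5-[(4-methoxybenzyl)oxy]-2-[(2E,6E)-3,7,11-trimethyldodeca-2,6,10-trien-1-yl]pentanoate | COc1ccc(COCCC[C@@](C/C=C(\C)CC/C=C(\C)CCC=C(C)C)(C(=O)OC(C(F)(F)F)C(F)(F)F)C(=O)[O-])cc1.[K+] | intermediate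
15 | potassium 2-{(2S)-2-{[(1,1,1,3,3,3-hexafluoropropan-2-yl)oxy]carbonyl}-5-[(4-methoxybenzyl)oxy]-2-[(2E,6E)-3,7,11-trimethyldodeca-2,6,10-trien-1-yl]pentanoyl}phenolate | COc1ccc(COCCC[C@@](C/C=C(\C)CC/C=C(\C)CCC=C(C)C)(C(=O)OC(C(F)(F)F)C(F)(F)F)C(=O)c2ccccc2[O-])cc1.[K+] | intermediate
16 | (3S)-3-{3-[(4-methoxybenzyl)oxy]propyl}-3-[(2E,6E)-3,7,11-trimethyldodeca-2,6,10-trien-1-yl]chroman-2,4-dione | COc1ccc(COCCC[C@@]2(C/C=C(\C)CC/C=C(\C)CCC=C(C)C)C(=O)Oc3ccccc3C2=O)cc1 | intermediate
17 | (3S)-3-(3-hydroxypropyl)-3-[(2E,6E)-3,7,11-trimethyldodeca-2,6,10-trien-1-yl]chroman-2,4-dione | OCCC[C@@]1(C/C=C(\C)CC/C=C(\C)CCC=C(C)C)C(=O)Oc2ccccc2C1=O | intermediate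
18 | 3-{(3S)-2,4-dioxo-3-[(2E,6E)-3,7,11-trimethyldodeca-2,6,10-trien-1-yl]chroman-3-yl}propanal | O=CCC[C@@]1(C/C=C(\C)CC/C=C(\C)CCC=C(C)C)C(=O)Oc2ccccc2C1=O | intermediate
19 | 3-{(3S)-2,4-dioxo-3-[(2E,6E)-3,7,11-trimethyldodeca-2,6,10-trien-1-yl]chroman-3-yl}propanoic acid | OC(=O)CC[C@@]1(C/C=C(\C)CC/C=C(\C)CCC=C(C)C)C(=O)Oc2ccccc2C1=O | intermediate
20 | dec-2-yn-1-ol | CCCCCCCC#CCO | starting material
21 | (2Z)-dec-2-en-1-ol | CCCCCCC/C=C\CO | intermediate
22 | (2Z)-dec-2-enal | CCCCCCC/C=C\C=O | intermediate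
23 | 1,4-bis(trimethylsilyl)buta-1,3-diyne | C[Si](C)(C)C#CC#C[Si](C)(C)C | starting material
24 | lithium 4-(trimethylsilyl)buta-1,3-diyn-1-ide | [Li+].[C-]#CC#C[Si](C)(C)C | intermediate
25 | buta-1,3-diyn-1-yl(trimethyl)silane | C#CC#C[Si](C)(C)C | intermediate
26 | (5S,6Z)-1-(trimethylsilyl)tetradec-6-ene-1,3-diyn-5-ol | CCCCCCC/C=C\[C@H](O)C#CC#C[Si](C)(C)C | intermediate
27 | tert-butyl(dimethyl){[(5S,6Z)-1-(trimethylsilyl)tetradec-6-ene-1,3-diyn-5-yl]oxy}silane | CCCCCCC/C=C\[C@H](O[Si](C)(C)C(C)(C)C)C#CC#C[Si](C)(C)C | intermediate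
28 | tert-butyl(dimethyl)[(5S,6Z)-tetradec-6-ene-1,3-diyn-5-yloxy]silane | CCCCCCC/C=C\[C@H](O[Si](C)(C)C(C)(C)C)C#CC#C | intermediate
29 | 3-{(3S)-2,4-dioxo-3-[(2E,6E)-3,7,11-trimethyldodeca-2,6,10-trien-1-yl]chroman-3-yl}propanoyl chloride | O=C(Cl)CC[C@@]1(C/C=C(\C)CC/C=C(\C)CCC=C(C)C)C(=O)Oc2ccccc2C1=O | intermediate
30 | (3S)-3-{(8S,9Z)-8-[(tert-butyldimethylsilyl)oxy]-3-oxoheptadeca-9-ene-4,6-diyn-1-yl}-3-[(2E,6E)-3,7,11-trimethyldodeca-2,6,10-trien-1-yl]chroman-2,4-dione | CCCCCCC/C=C\[C@H](O[Si](C)(C)C(C)(C)C)C#CC#CC(=O)CC[C@@]1(C/C=C(\C)CC/C=C(\C)CCC=C(C)C)C(=O)Oc2ccccc2C1=O | intermediate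
31 | (3S)-3-[(8S,9Z)-8-hydroxy-3-oxoheptadeca-9-ene-4,6-diyn-1-yl]-3-[(2E,6E)-3,7,11-trimethyldodeca-2,6,10-trien-1-yl]chroman-2,4-dione | CCCCCCC/C=C\[C@H](O)C#CC#CC(=O)CC[C@@]1(C/C=C(\C)CC/C=C(\C)CCC=C(C)C)C(=O)Oc2ccccc2C1=O | target

Total step count: 18. Longest linear sequence: 11 steps (steps 2 to 10, then 17 and 18, from mono-tert-butyl malonate).

Steps most likely to fail

Step 8. The aryl anion may be protonated before the acyl shift, which would stop at an O-aryl ester. It may instead attack the distal ester through the six-membered path, which would swap the roles of the two carbonyls and erode the enantiopurity at C3. Benzyne may also be lost to the liberated alkoxide or to ene reaction with the farnesyl chain. The fallback uses known reactions only and fixes by construction which carbonyl becomes the ketone. It sets out from 12, which the α-chloroenamine converts into the malonyl chloride F1. Negishi acylation of F1 with {2-[(tert-butyldimethylsilyl)oxy]phenyl}zinc iodide (from the aryl iodide with Zn and LiCl) under Pd(PPh3)4, a zerovalent palladium catalyst, in THF at rt should give the silyl-protected 2-hydroxyaryl ketone F2. TBAF in THF at 0 °C then unmasks the phenoxide, which closes on the hexafluoroisopropyl ester, and the sequence comes back to the route at 16.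

Step 4. The enolate of 5 carries a much larger α-substituent than the small alkyl groups for which this catalyst type is proven, so facial discrimination may be poor, and alkylation at −40 °C may be sluggish. The fallback gives up asymmetric induction for resolution. It sets out from 5 and 6, which are combined under achiral phase-transfer conditions (tetrabutylammonium bromide, 50% aq KOH, toluene, 0 °C) to give the racemic diester F3. The enantiomers of F3 are separated by preparative chromatography on a polysaccharide chiral stationary phase, and the R enantiomer re-enters the route as 7.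

Step 17. The terminal diyne may be lost to oxidative homocoupling or decomposition under copper and amine, the amine may turn the acid chloride into a ketene, and the amine may add to the diynone once formed. The fallback replaces the copper acetylide by a preformed tin acetylide and needs neither amine nor copper. It sets out from 28, which is deprotonated with LiHMDS in THF at −78 °C and quenched with Bu3SnCl to give the alkynylstannane F4. Stille acylation of F4 with the acid chloride 29 under PdCl2(PPh3)2 (precatalyst reduced in the flask to zerovalent palladium) in THF at 50 °C comes back to the route at 30.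

Further compounds

F1 | step 8 | 1,1,1,3,3,3-hexafluoropropan-2-yl (2R)-2-(chlorocarbonyl)-5-[(4-methoxybenzyl)oxy]-2-[(2E,6E)-3,7,11-trimethyldodeca-2,6,10-trien-1-yl]pentanoate | COc1ccc(COCCC[C@@](C/C=C(\C)CC/C=C(\C)CCC=C(C)C)(C(=O)OC(C(F)(F)F)C(F)(F)F)C(=O)Cl)cc1
F2 | step 8 | 1,1,1,3,3,3-hexafluoropropan-2-yl (2S)-2-{2-[(tert-butyldimethylsilyl)oxy]benzoyl}-5-[(4-methoxybenzyl)oxy]-2-[(2E,6E)-3,7,11-trimethyldodeca-2,6,10-trien-1-yl]pentanoate | COc1ccc(COCCC[C@@](C/C=C(\C)CC/C=C(\C)CCC=C(C)C)(C(=O)OC(C(F)(F)F)C(F)(F)F)C(=O)c2ccccc2O[Si](C)(C)C(C)(C)C)cc1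
F3 | step 4 | racemic 1-tert-butyl 3-(2,2-diphenylethyl) 2-{3-[(4-methoxybenzyl)oxy]propyl}-2-[(2E,6E)-3,7,11-trimethyldodeca-2,6,10-trien-1-yl]malonate | COc1ccc(COCCCC(C/C=C(\C)CC/C=C(\C)CCC=C(C)C)(C(=O)OCC(c2ccccc2)c2ccccc2)C(=O)OC(C)(C)C)cc1
F4 | step 17 | tributyl{(5S,6Z)-5-[(tert-butyldimethylsilyl)oxy]tetradec-6-ene-1,3-diyn-1-yl}stannane | CCCCCCC/C=C\[C@H](O[Si](C)(C)C(C)(C)C)C#CC#C[Sn](CCCC)(CCCC)CCCC
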